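**Retrosynthetic overview**

- Locants used throughout (also for the descriptors): lactone C=O is C1, its CH2 is C2, the peroxy CH is C3, the methyl carbinol carbon is C4, the ring CH2 is C5, the methyl- and chain-bearing peroxy carbon is C6; O1 sits on C3, O2 on C6. The strategy rests on the 1,2-dioxane ring: its two quaternary carbons C4 and C6 are 1,3-related through C5, and C4 is vicinal to the peroxy carbon C3, so C4 is read as a former ketone carbon and C6 as a former cation.
- First ring (1,2-dioxane): C4–C5 and C6–O2 are disconnected to methyl (R)-4-oxo-3-(triethylsilylperoxy)pentanoate and a 2-methyl-1-en-3-yne that carries the arylalkyl chain; the alkynyl group stabilises the C6 cation and steers C6.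
- Second ring (γ-lactone): the C4 hydroxyl closes onto the C1 ester after the alkyne has been saturated with diimide; the phenol is freed last.
- Silyl peroxide: silatropic singlet-oxygen ene reaction of the levulinate silyl enol ether, then chromatographic resolution. Enyne: Sonogashira coupling, hydrogenation, iodination and acetylide alkylation.

Key step: step 9

Assumption: the absolute configuration of the resolved silyl peroxide is not predicted from elution order; it is assigned on a sample by conversion to methyl 3-hydroxy-4-oxopentanoate and Mosher ester analysis, and the (R) enantiomer is carried forward.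

**Route**

Step 1
Reactants: 1 methyl levulinate
Product: 2 methyl (Z)-4-(triethylsilyloxy)pent-3-enoate
Conditions: Et3SiCl, NaI, Et3N, MeCN, rt
Reagents that add atoms: chlorotriethylsilane, CC[Si](Cl)(CC)CC
Why: Silyl enol ether formation under equilibrating conditions (Et3SiI formed in the flask) should give the more substituted enol ether toward C3, mainly Z; both geometries lead to the same product in step 2.

Step 2
Reactants: 2 methyl (Z)-4-(triethylsilyloxy)pent-3-enoate
Product: 3 methyl 4-oxo-3-(triethylsilylperoxy)pentanoate (racemic)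
Conditions: O2, visible light, tetraphenylporphyrin (cat.), CH2Cl2, −30 °C
Reagents that add atoms: dioxygen, O=O
Why: Schenck ene reaction of singlet oxygen in its silatropic mode: oxygen adds to the nucleophilic C3 and the Et3Si group shifts from the enol oxygen to the terminal peroxy oxygen, which should give the α-silylperoxy ketone directly; C3 is formed racemic.

Step 3
Reactants: 3 methyl 4-oxo-3-(triethylsilylperoxy)pentanoate (racemic)
Product: 4 methyl (R)-4-oxo-3-(triethylsilylperoxy)pentanoate
Conditions: preparative HPLC, amylose tris(3,5-dimethylphenylcarbamate) phase, hexane/i-PrOH, rt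
Reagents that add atoms: none
Why: Chromatographic resolution on a chiral stationary phase supplies the C3 stereocenter without exposing the base-sensitive α-peroxy ketone to any reagent; the (R) enantiomer is identified as stated in the assumption.

Step 4
Reactants: 5 4-iodophenol
Product: 6 tert-butyl(4-iodophenoxy)dimethylsilane
Conditions: TBSCl, imidazole, DMF, rt
Reagents that add atoms: tert-butylchlorodimethylsilane, CC(C)(C)[Si](C)(C)Cl
Why: Silyl ether formation masks the acidic phenol for the organometallic steps, and the aryl silyl ether should survive SnCl4 at low temperature.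

Step 5
Reactants: 6 tert-butyl(4-iodophenoxy)dimethylsilane; 7 oct-7-yn-1-ol
Product: 8 8-[4-(tert-butyldimethylsilyloxy)phenyl]oct-7-yn-1-ol
Conditions: Pd(PPh3)2Cl2 (cat.), CuI (cat.), Et3N, THF, rt
Reagents that add atoms: none
Why: Sonogashira coupling of an aryl iodide with a terminal alkyne; the free primary alcohol is tolerated.

Step 6
Reactants: 8 8-[4-(tert-butyldimethylsilyloxy)phenyl]oct-7-yn-1-ol
Product: 9 8-[4-(tert-butyldimethylsilyloxy)phenyl]octan-1-ol
Conditions: H2 (1 atm), Pd/C, EtOAc, rt
Reagents that add atoms: none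
Why: Heterogeneous catalytic hydrogenation saturates the aryl alkyne; EtOAc is chosen so that the aryl silyl ether is not solvolysed.

Step 7
Reactants: 9 8-[4-(tert-butyldimethylsilyloxy)phenyl]octan-1-ol
Product: 10 tert-butyl[4-(8-iodooctyl)phenoxy]dimethylsilane
Conditions: I2, PPh3, imidazole, CH2Cl2, 0 °C to rt
Reagents that add atoms: iodine, II
Why: Appel-type iodination of a primary alcohol by SN2 displacement of the alkoxyphosphonium ion.

Step 8
Reactants: 10 tert-butyl[4-(8-iodooctyl)phenoxy]dimethylsilane; 11 2-methylbut-1-en-3-yne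
Product: 13 tert-butyldimethyl[4-(11-methyldodec-11-en-9-yn-1-yl)phenoxy]silane, via lithium acetylide 12 (not isolated)
Conditions: 11 (1.5 equiv), n-BuLi, THF, −78 °C; then 10, DMPU, −78 °C to rt
Reagents that add atoms: none
Why: Deprotonation of the terminal alkyne and SN2 alkylation of the lithium acetylide by the primary iodide in a dipolar cosolvent, a standard acetylide alkylation.

Step 9
Reactants: 4 methyl (R)-4-oxo-3-(triethylsilylperoxy)pentanoate; 13 tert-butyldimethyl[4-(11-methyldodec-11-en-9-yn-1-yl)phenoxy]silane
Product: 15 methyl [(3R,4R,6R)-6-{10-[4-(tert-butyldimethylsilyloxy)phenyl]dec-1-yn-1-yl}-4-hydroxy-4,6-dimethyl-1,2-dioxan-3-yl]acetate, via propargylic cation 14 (not isolated)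
Conditions: SnCl4 (1.2 equiv), 2,6-di-tert-butyl-4-methylpyridine (0.2 equiv), CH2Cl2, −78 °C, 4 then 13 (1.5 equiv), to −40 °C; aq. NaHCO3
Reagents that add atoms: none
Why: Proposed new method: SnCl4 chelates the ketone oxygen and the C3 peroxy oxygen of 4, the CH2 terminus of the 1,1-disubstituted alkene of 13 adds to the activated C4 carbonyl in a Prins-type step (C4–C5) to give the tertiary propargylic, allenyl-delocalised cation 14 at C6, and the silicon-bearing peroxy oxygen captures this cation (C6–O2) with loss of the silyl group as Et3SiCl. The closest known reactions are the SnCl4-mediated (3+2) annulation of triethylsilylperoxy carbenium ions with alkenes to 1,2-dioxolanes and the silyl-triflate-mediated condensation of α-silylperoxy esters with carbonyl compounds to 1,2,4-trioxan-5-ones; neither adds an alkene to the carbonyl carbon of an α-silylperoxy ketone to make a 1,2-dioxane. The ring closes by O-attack on the propargylic terminus of the cation through a chair-like six-membered transition state (6-exo with respect to the allenyl π bond; attack at the distal allenyl carbon would need an eight-membered ring). C4 is set by the five-membered tin chelate, whose face anti to the CH2CO2Me arm on C3 is open to the alkene, so the C4 oxygen ends cis to the arm (4R). C6 is set in the ring closure: the chelate holds the C4–O bond axial and the arm equatorial, the C6 methyl takes the equatorial site and the slim alkynyl group the axial site on the side of the C4 oxygen (6R, which becomes 6S by priority change once the alkyne is saturated). The step needs C–C bond formation to outrun Lewis-acid fragmentation of the α-peroxy ketone and needs the ketone to react in preference to the ester and the alkene in preference to the silyloxyarene; chelation activates only the ketone, low temperature and the proton scavenger hold back O–O heterolysis, and attack through the CH2 terminus is the only mode that gives a tertiary, alkyne-stabilised cation.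

Step 10
Reactants: 15 methyl [(3R,4R,6R)-6-{10-[4-(tert-butyldimethylsilyloxy)phenyl]dec-1-yn-1-yl}-4-hydroxy-4,6-dimethyl-1,2-dioxan-3-yl]acetate
Product: 17 methyl [(3R,4R,6S)-6-{10-[4-(tert-butyldimethylsilyloxy)phenyl]decyl}-4-hydroxy-4,6-dimethyl-1,2-dioxan-3-yl]acetate, via cis-alkene 16 (not isolated)
Conditions: KO2CN=NCO2K (excess, in portions), AcOH, CH2Cl2, 0 °C to rt
Reagents that add atoms: none
Why: Diimide reduction: concerted syn transfer of H2 to the C≡C bond and then to the cis-alkene leaves the O–O bond, the ester and the arene untouched; it is done before lactonisation so that the ionisable propargylic C6–O bond is gone before acid is applied, and C6 keeps its configuration.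

Step 11
Reactants: 17 methyl [(3R,4R,6S)-6-{10-[4-(tert-butyldimethylsilyloxy)phenyl]decyl}-4-hydroxy-4,6-dimethyl-1,2-dioxan-3-yl]acetate
Product: 18 O-tert-butyldimethylsilyl plakortolide S, the (3R,4R,6S) γ-lactone cis-fused to the 1,2-dioxane across C3–C4
Conditions: TsOH·H2O (cat.), PhMe, rt to 40 °C
Reagents that add atoms: none
Why: Acid-catalysed intramolecular transesterification (lactonisation): the C4 hydroxyl and the C3 acetate arm are cis, so the five-membered lactone should close as the cis-fused ring with loss of methanol and without touching a stereocenter.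

Step 12
Reactants: 18 O-tert-butyldimethylsilyl plakortolide S
Product: 19 plakortolide S
Conditions: HF·pyridine, pyridine, THF, 0 °C to rt
Reagents that add atoms: none
Why: Fluoride cleavage of the aryl silyl ether under buffered acidic conditions, which avoid the base-induced fragmentation of the β-peroxy lactone.

**Compound list**

1 | methyl levulinate | CC(=O)CCC(=O)OC | starting material
2 | methyl (Z)-4-(triethylsilyloxy)pent-3-enoate | C/C(O[Si](CC)(CC)CC)=C/CC(=O)OC | intermediate
3 | methyl 4-oxo-3-(triethylsilylperoxy)pentanoate, racemic | COC(=O)CC(OO[Si](CC)(CC)CC)C(C)=O | intermediate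
4 | methyl (R)-4-oxo-3-(triethylsilylperoxy)pentanoate | COC(=O)C[C@H](C(C)=O)OO[Si](CC)(CC)CC | intermediate
5 | 4-iodophenol | Oc1ccc(I)cc1 | starting material
6 | tert-butyl(4-iodophenoxy)dimethylsilane | CC(C)(C)[Si](C)(C)Oc1ccc(I)cc1 | intermediate
7 | oct-7-yn-1-ol | OCCCCCCC#C | starting material
8 | 8-[4-(tert-butyldimethylsilyloxy)phenyl]oct-7-yn-1-ol | OCCCCCCC#Cc1ccc(O[Si](C)(C)C(C)(C)C)cc1 | intermediate
9 | 8-[4-(tert-butyldimethylsilyloxy)phenyl]octan-1-ol | OCCCCCCCCc1ccc(O[Si](C)(C)C(C)(C)C)cc1 | intermediate
10 | tert-butyl[4-(8-iodooctyl)phenoxy]dimethylsilane | ICCCCCCCCc1ccc(O[Si](C)(C)C(C)(C)C)cc1 | intermediate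
11 | 2-methylbut-1-en-3-yne | C=C(C)C#C | starting material
12 | lithium acetylide of 11 (1-lithio-3-methylbut-3-en-1-yne) | [Li]C#CC(C)=C | intermediate
13 | tert-butyldimethyl[4-(11-methyldodec-11-en-9-yn-1-yl)phenoxy]silane | C=C(C)C#CCCCCCCCCc1ccc(O[Si](C)(C)C(C)(C)C)cc1 | intermediate
14 | C6 propargylic cation with trichlorostannyl alkoxide on C4 and the silyl peroxide on C3 intact, chloride counter-ion | C[C+](C#CCCCCCCCCc1ccc(O[Si](C)(C)C(C)(C)C)cc1)C[C@@](C)(O[Sn](Cl)(Cl)Cl)[C@@H](CC(=O)OC)OO[Si](CC)(CC)CC.[Cl-] | intermediate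
15 | methyl [(3R,4R,6R)-6-{10-[4-(tert-butyldimethylsilyloxy)phenyl]dec-1-yn-1-yl}-4-hydroxy-4,6-dimethyl-1,2-dioxan-3-yl]acetate | C[C@]1(C#CCCCCCCCCc2ccc(O[Si](C)(C)C(C)(C)C)cc2)C[C@@](C)(O)[C@@H](CC(=O)OC)OO1 | intermediate
16 | methyl [(3R,4R,6R)-6-{(Z)-10-[4-(tert-butyldimethylsilyloxy)phenyl]dec-1-en-1-yl}-4-hydroxy-4,6-dimethyl-1,2-dioxan-3-yl]acetate | C[C@]1(/C=C\CCCCCCCCc2ccc(O[Si](C)(C)C(C)(C)C)cc2)C[C@@](C)(O)[C@@H](CC(=O)OC)OO1 | intermediate
17 | methyl [(3R,4R,6S)-6-{10-[4-(tert-butyldimethylsilyloxy)phenyl]decyl}-4-hydroxy-4,6-dimethyl-1,2-dioxan-3-yl]acetate | C[C@]1(CCCCCCCCCCc2ccc(O[Si](C)(C)C(C)(C)C)cc2)C[C@@](C)(O)[C@@H](CC(=O)OC)OO1 | intermediate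
18 | O-tert-butyldimethylsilyl plakortolide S, (3R,4R,6S) | C[C@]1(CCCCCCCCCCc2ccc(O[Si](C)(C)C(C)(C)C)cc2)C[C@@]2(C)OC(=O)C[C@H]2OO1 | intermediate
19 | plakortolide S, (3R,4R,6S) | C[C@]1(CCCCCCCCCCc2ccc(O)cc2)C[C@@]2(C)OC(=O)C[C@H]2OO1 | target

**Step count and risks**

Total: 12 steps. Longest linear sequence: 9 steps (steps 4 to 12, from 4-iodophenol 5); the peroxide branch is 3 steps before the key step.

Step 9 (Proposed new method). What may go wrong: Lewis-acid fragmentation of the α-silylperoxy ketone (O–O heterolysis or C3–C4 cleavage) may outrun the slow addition of a weakly nucleophilic alkene to a ketone; the propargylic cation may lose a proton or pick up chloride before the ring closes; facial control at C4 or the axial preference at C6 may be lower than planned. Fallback by known chemistry, setting out from aryl iodide 6 and ketone 4 and coming back at hydroxy ester 17: the two bonds are made in two separate operations with the chain already saturated.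
- Sonogashira coupling of 6 with methyl undec-10-ynoate (conditions of step 5) would give methyl 11-[4-(tert-butyldimethylsilyloxy)phenyl]undec-10-ynoate F1.
- Hydrogenation (conditions of step 6) would give methyl 11-[4-(tert-butyldimethylsilyloxy)phenyl]undecanoate F2.
- Double addition of Me3SiCH2MgCl/CeCl3 (THF, −78 °C to rt) would give 2-{10-[4-(tert-butyldimethylsilyloxy)phenyl]decyl}-1,3-bis(trimethylsilyl)propan-2-ol F3, and Peterson elimination on silica gel the allylsilane tert-butyldimethyl(4-{11-[(trimethylsilyl)methyl]dodec-11-en-1-yl}phenoxy)silane F4.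
- Chelation-controlled Hosomi–Sakurai addition of F4 to 4 (SnCl4, CH2Cl2, −78 °C) would form C4–C5 and give methyl (3R,4R)-16-[4-(tert-butyldimethylsilyloxy)phenyl]-4-hydroxy-4-methyl-6-methylidene-3-(triethylsilylperoxy)hexadecanoate F5; an allylsilane is far more nucleophilic than the enyne, so addition should outrun fragmentation.
- Methanolysis of the silyl peroxide (HCl cat., MeOH, 0 °C) would free methyl (3R,4R)-16-[4-(tert-butyldimethylsilyloxy)phenyl]-3-hydroperoxy-4-hydroxy-4-methyl-6-methylidenehexadecanoate F6.
- Cycloperoxymercuration (Hg(OAc)2, CH2Cl2, rt) would form C6–O2 by 6-exo attack of the hydroperoxide on the more substituted alkene carbon and give methyl [(3R,4R,6S)-6-(acetoxymercuriomethyl)-6-{10-[4-(tert-butyldimethylsilyloxy)phenyl]decyl}-4-hydroxy-4-methyl-1,2-dioxan-3-yl]acetate F7.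
- Demercuration (NaBH4, THF/H2O, 0 °C) would give 17 after separation from its C6 epimer, because this closure is not expected to be selective at C6.
- The route is rejoined at step 11, and the alkyne reduction of step 10 falls away.

Step 3. What may go wrong: incomplete separation of the enantiomers of a small, flexible molecule without an aromatic group on the chiral phase, or slow alcoholysis of the Si–O–O bond on the column. Fallback, setting out from racemate 3 and coming back at 4: resolution through diastereomers.
- Methanolysis (PPTS, MeOH, 0 °C) would give methyl 3-hydroperoxy-4-oxopentanoate F8.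
- PPTS-catalysed addition of the hydroperoxide to the chiral enol ether 2-{[(1R,2S)-2-phenylcyclohexyl]oxy}prop-1-ene would give two perketals separable on silica gel: methyl (3R)-4-oxo-3-[(2-{[(1R,2S)-2-phenylcyclohexyl]oxy}propan-2-yl)peroxy]pentanoate F9 and methyl (3S)-4-oxo-3-[(2-{[(1R,2S)-2-phenylcyclohexyl]oxy}propan-2-yl)peroxy]pentanoate F10.
- Mild acid hydrolysis of F9 (AcOH, THF, H2O, rt) would release methyl (R)-3-hydroperoxy-4-oxopentanoate F11.
- Silylation (Et3SiCl, imidazole, CH2Cl2, 0 °C) would return 4.

Step 2. What may go wrong: competition of the prototropic ene mode (hydrogen abstraction in place of the silyl shift) and cleavage of the α-peroxy ketone under prolonged irradiation. Fallback, setting out from silyl enol ether 2 and coming back at racemate 3: a radical route in place of the singlet-oxygen route.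
- Saegusa–Ito dehydrogenation (Pd(OAc)2, MeCN, rt) would give methyl (E)-4-oxopent-2-enoate F12.
- Cobalt-catalysed hydroperoxysilylation (Co(acac)2 cat., O2, Et3SiH, ClCH2CH2Cl, rt; Isayama–Mukaiyama reaction) would give 3: hydrogen-atom transfer to the carbon β to the ketone, the stronger acceptor, leaves the α-keto radical at C3, which is trapped by O2 and silylated. Any regioisomeric α-peroxy ester would be removed by chromatography.

**Further compounds**

F1 | step 9 | methyl 11-[4-(tert-butyldimethylsilyloxy)phenyl]undec-10-ynoate | COC(=O)CCCCCCCCC#Cc1ccc(O[Si](C)(C)C(C)(C)C)cc1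
F2 | step 9 | methyl 11-[4-(tert-butyldimethylsilyloxy)phenyl]undecanoate | COC(=O)CCCCCCCCCCc1ccc(O[Si](C)(C)C(C)(C)C)cc1
F3 | step 9 | 2-{10-[4-(tert-butyldimethylsilyloxy)phenyl]decyl}-1,3-bis(trimethylsilyl)propan-2-ol | C[Si](C)(C)CC(O)(C[Si](C)(C)C)CCCCCCCCCCc1ccc(O[Si](C)(C)C(C)(C)C)cc1
F4 | step 9 | tert-butyldimethyl(4-{11-[(trimethylsilyl)methyl]dodec-11-en-1-yl}phenoxy)silane | C=C(C[Si](C)(C)C)CCCCCCCCCCc1ccc(O[Si](C)(C)C(C)(C)C)cc1
F5 | step 9 | methyl (3R,4R)-16-[4-(tert-butyldimethylsilyloxy)phenyl]-4-hydroxy-4-methyl-6-methylidene-3-(triethylsilylperoxy)hexadecanoate | C=C(CCCCCCCCCCc1ccc(O[Si](C)(C)C(C)(C)C)cc1)C[C@@](C)(O)[C@@H](CC(=O)OC)OO[Si](CC)(CC)CC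
F6 | step 9 | methyl (3R,4R)-16-[4-(tert-butyldimethylsilyloxy)phenyl]-3-hydroperoxy-4-hydroxy-4-methyl-6-methylidenehexadecanoate | C=C(CCCCCCCCCCc1ccc(O[Si](C)(C)C(C)(C)C)cc1)C[C@@](C)(O)[C@@H](CC(=O)OC)OO
F7 | step 9 | methyl [(3R,4R,6S)-6-(acetoxymercuriomethyl)-6-{10-[4-(tert-butyldimethylsilyloxy)phenyl]decyl}-4-hydroxy-4-methyl-1,2-dioxan-3-yl]acetate | CC(=O)O[Hg]C[C@]1(CCCCCCCCCCc2ccc(O[Si](C)(C)C(C)(C)C)cc2)C[C@@](C)(O)[C@@H](CC(=O)OC)OO1
F8 | step 3 | methyl 3-hydroperoxy-4-oxopentanoate, racemic | COC(=O)CC(OO)C(C)=O
F9 | step 3 | methyl (3R)-4-oxo-3-[(2-{[(1R,2S)-2-phenylcyclohexyl]oxy}propan-2-yl)peroxy]pentanoate | COC(=O)C[C@H](C(C)=O)OOC(C)(C)O[C@@H]1CCCC[C@H]1c1ccccc1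
F10 | step 3 | methyl (3S)-4-oxo-3-[(2-{[(1R,2S)-2-phenylcyclohexyl]oxy}propan-2-yl)peroxy]pentanoate | COC(=O)C[C@@H](C(C)=O)OOC(C)(C)O[C@@H]1CCCC[C@H]1c1ccccc1
F11 | step 3 | methyl (R)-3-hydroperoxy-4-oxopentanoate | COC(=O)C[C@H](C(C)=O)OO
F12 | step 2 | methyl (E)-4-oxopent-2-enoate | COC(=O)/C=C/C(C)=O
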